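The γ-butyrolactone of the lower half is cut between its carbonyl carbon C2′ and C3′H2. Drawn with the C4′ methyl as an exocyclic methylene, O1′ (on C5′) and C3′ are both allylic to C4′, so the lactone maps onto a six-membered cyclic carbonate (a 5-methylene-1,3-dioxan-2-one). Zerovalent palladium ionises its primary C–O bond, expels CO2 and, under CO, joins the tethered alkoxide and the π-allyl terminus through a new carbonyl. This ring contraction gives a β-methylene lactone whose hydrogenation sets C4′. The C2 quaternary centre comes from a copper-catalysed enantioselective alkynylation of a chromone ester. One monomer serves both halves, joined by Suzuki coupling after one lactone is opened and masked.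

Key step: step 7

Assumption: each aryl ring carries only one non-hydrogen group ortho to the C6–C6′ bond, so the biaryl axis rotates freely and no axial configuration needs control.

Step 1
Reactants: 1 2′,6′-dihydroxyacetophenone; 2 dimethyl oxalate
Product: 4 methyl 5-hydroxy-4-oxo-4H-chromene-2-carboxylate, via diketo ester 3 (not isolated)
Conditions: NaOMe, MeOH, reflux; then HCl, MeOH, reflux
Reagents that add atoms: none
Why: Crossed Claisen condensation of the acetophenone enolate with the oxalate, then acid-catalysed cyclodehydration (Kostanecki-type chromone synthesis), should give the chromone, the symmetry of 1 leaving the second hydroxyl as C5–OH.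

Step 2
Reactants: 4 methyl 5-hydroxy-4-oxo-4H-chromene-2-carboxylate; 5 phenylacetylene
Product: 8 methyl (2S)-5-hydroxy-4-oxo-2-(phenylethynyl)chromane-2-carboxylate, via benzopyrylium triflate 6 (not isolated), via cyclic silyl enol ether 7 (not isolated)
Conditions: iPr2Si(OTf)2, 2,6-lutidine, CH2Cl2, 0 °C; then CuI (10 mol%), indane-fused bis(oxazoline) ligand (12 mol%), iPr2NEt, −40 °C; then Et3N·3HF
Reagents that add atoms: none
Why: The chelating silyl bis(triflate) turns the 5-hydroxychromone into a 4-siloxybenzopyrylium, and copper-catalysed enantioselective alkynylation by the bis(oxazoline)–copper acetylide on the Si face of C2 (O1 > CO2Me > C3, ligand antipode chosen for that face) should set the (S)-tertiary ether before fluoride frees ketone and phenol.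

Step 3
Reactants: 8 methyl (2S)-5-hydroxy-4-oxo-2-(phenylethynyl)chromane-2-carboxylate
Product: 9 methyl (2S)-5-hydroxy-4-oxo-2-[(Z)-2-phenylethenyl]chromane-2-carboxylate
Conditions: H2 (1 atm), Pd/CaCO3 poisoned with Pb(OAc)2, quinoline, EtOAc, rt
Reagents that add atoms: none
Why: Lindlar semi-hydrogenation adds H2 syn on the poisoned surface and should stop at the Z-alkene without touching ketone, ester or phenol.

Step 4
Reactants: 9 methyl (2S)-5-hydroxy-4-oxo-2-[(Z)-2-phenylethenyl]chromane-2-carboxylate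
Product: 11 methyl (2S)-2-formyl-5-hydroxy-4-oxochromane-2-carboxylate, via ozonide 10 (not isolated)
Conditions: O3, CH2Cl2, −78 °C; then Me2S, −78 °C to rt; benzaldehyde removed by chromatography
Reagents that add atoms: ozone, [O-][O+]=O
Why: Ozonolysis with reductive work-up should cleave the styrene far faster than the acyl-deactivated phenol ring, leaving the former alkyne carbon as a formyl group on the non-enolisable quaternary C2.

Step 5
Reactants: 11 methyl (2S)-2-formyl-5-hydroxy-4-oxochromane-2-carboxylate; 12 2-bromoprop-2-en-1-ol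
Product: 13 methyl (2S)-5-hydroxy-2-[(1R)-1-hydroxy-2-(hydroxymethyl)prop-2-en-1-yl]-4-oxochromane-2-carboxylate
Conditions: CrCl2 (6 equiv), NiCl2 (2 mol%), DMSO, rt
Reagents that add atoms: none
Why: The Nozaki–Hiyama–Kishi alkenylation is aldehyde-selective beside ketone and esters, and Felkin–Anh addition anti to the C2–O1 bond with the flat ester outside (the same face as in an ester–aldehyde chelate attacked from the O1 side) places the alkenylchromium on the Re face and should give the (R)-carbinol.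

Step 6
Reactants: 13 methyl (2S)-5-hydroxy-2-[(1R)-1-hydroxy-2-(hydroxymethyl)prop-2-en-1-yl]-4-oxochromane-2-carboxylate
Product: 15 methyl (2S)-5-hydroxy-2-[(4R)-5-methylidene-2-oxo-1,3-dioxan-4-yl]-4-oxochromane-2-carboxylate, via imidazole-1-carboxylate 14 (not isolated)
Conditions: CDI, CH2Cl2, 0 °C to rt; then DMAP (cat.), 40 °C
Reagents that add atoms: 1,1′-carbonyldiimidazole, O=C(n1ccnc1)n1ccnc1
Why: Acyl transfer from CDI to the unhindered primary allylic hydroxyl and 6-exo-trig closure by the secondary hydroxyl (cyclic carbonate formation) should give the dioxanone, the chelated phenol being too poor a nucleophile to compete and no stereocentre being touched.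

Step 7
Reactants: 15 methyl (2S)-5-hydroxy-2-[(4R)-5-methylidene-2-oxo-1,3-dioxan-4-yl]-4-oxochromane-2-carboxylate
Product: 16 methyl (2S)-5-hydroxy-2-[(2R)-3-methylidene-5-oxooxolan-2-yl]-4-oxochromane-2-carboxylate
Conditions: Pd2(dba)3·CHCl3 (2.5 mol%), PPh3 (10 mol%), CO (20 atm), THF, 50 °C
Reagents that add atoms: carbon monoxide, [C-]#[O+]
Why: Zerovalent palladium ionises the primary allylic C–O bond of the dioxanone and CO2 is lost, leaving a 2-substituted π-allylpalladium whose alkoxide (the oxygen on C5′) stays tethered; CO is then taken up between that oxygen and palladium, and C–C reductive elimination with the allyl terminus forges C2′–C3′ (the alternative ordering, CO insertion into the allyl–palladium bond then acyl transfer to the alkoxide, gives the same lactone). The closest known reaction type is the Tsuji-type decarboxylative carbonylation of allylic and propargylic carbonates and of cyclic carbonates or carbamates that give zwitterionic π-allylpalladium species. The five-membered lactone closes by reductive elimination from a six-membered (alkoxycarbonyl)(allyl)palladacycle, a net contraction of the six-membered carbonate ring. No stereocentre is created, and C5′ keeps its configuration because its own C–O bond is never ionised. The step needs ionisation at the primary and not the secondary allylic C–O bond, which the neopentyl, electron-poor C5′ secures; it needs CO capture to beat O-allylation and β-hydride loss, which CO pressure, the absence of any external nucleophile and the strain of the alternative oxetane secure. Regiochemistry of carbonylation is not an issue because both allyl termini are CH2.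

Step 8
Reactants: 16 methyl (2S)-5-hydroxy-2-[(2R)-3-methylidene-5-oxooxolan-2-yl]-4-oxochromane-2-carboxylate
Product: 17 methyl (2S)-5-hydroxy-2-[(2R,3S)-3-methyl-5-oxooxolan-2-yl]-4-oxochromane-2-carboxylate
Conditions: H2 (1 atm), Rh/Al2O3, EtOAc, rt
Reagents that add atoms: none
Why: Heterogeneous hydrogenation (rhodium chosen to avoid hydrogenolysis of the allylic C5′–O bond) delivers hydrogen to the exocyclic alkene from the lactone face opposite the bulky C2 substituent on C5′, so the new methyl should end cis to it (C4′ = S), and any butenolide isomer of 16 reduces in the same sense.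

Step 9
Reactants: 17 methyl (2S)-5-hydroxy-2-[(2R,3S)-3-methyl-5-oxooxolan-2-yl]-4-oxochromane-2-carboxylate
Product: 18 methyl (2S)-5-hydroxy-6-iodo-2-[(2R,3S)-3-methyl-5-oxooxolan-2-yl]-4-oxochromane-2-carboxylate
Conditions: NIS (1.05 equiv), TFA (cat.), MeCN, 0 °C
Reagents that add atoms: N-iodosuccinimide, O=C1CCC(=O)N1I
Why: Electrophilic aromatic iodination should go to C6, which is ortho to the chelated 5-hydroxyl and para to O1, the usual first site of halogenation in 5-hydroxychromanones.

Step 10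
Reactants: 18 methyl (2S)-5-hydroxy-6-iodo-2-[(2R,3S)-3-methyl-5-oxooxolan-2-yl]-4-oxochromane-2-carboxylate
Product: 19 methyl (2S)-5-(benzyloxy)-6-iodo-2-[(2R,3S)-3-methyl-5-oxooxolan-2-yl]-4-oxochromane-2-carboxylate
Conditions: BnBr, K2CO3, DMF, rt
Reagents that add atoms: benzyl bromide, BrCc1ccccc1
Why: Williamson etherification of the phenoxide should proceed cleanly because carbonate is too weak a base to enolise C3 appreciably, so lactone and C2 stay intact.

Step 11
Reactants: 19 methyl (2S)-5-(benzyloxy)-6-iodo-2-[(2R,3S)-3-methyl-5-oxooxolan-2-yl]-4-oxochromane-2-carboxylate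
Product: 21 benzyl (3S,4R)-4-[(2S)-5-(benzyloxy)-6-iodo-2-(methoxycarbonyl)-4-oxochroman-2-yl]-4-hydroxy-3-methylbutanoate, via lithium carboxylate 20 (not isolated)
Conditions: LiOH·H2O (1.05 equiv), THF/H2O, 0 °C; evaporate; then BnBr, Bu4NBr (cat.), DMF, rt
Reagents that add atoms: lithium hydroxide, [Li+].[OH-]; benzyl bromide, BrCc1ccccc1
Why: Saponification should open the unhindered γ-lactone faster than the neopentyl methyl ester, and SN2 alkylation of the carboxylate under neutral conditions gives the benzyl ester without activating the acyl group, no bond to a stereocentre being broken.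

Step 12
Reactants: 21 benzyl (3S,4R)-4-[(2S)-5-(benzyloxy)-6-iodo-2-(methoxycarbonyl)-4-oxochroman-2-yl]-4-hydroxy-3-methylbutanoate
Product: 22 benzyl (3S,4R)-4-[(benzyloxy)methoxy]-4-[(2S)-5-(benzyloxy)-6-iodo-2-(methoxycarbonyl)-4-oxochroman-2-yl]-3-methylbutanoate
Conditions: BOMCl, iPr2NEt, Bu4NI (cat.), CH2Cl2, rt
Reagents that add atoms: benzyl chloromethyl ether, ClCOCc1ccccc1
Why: O-Alkylation with the highly reactive chloromethyl ether under iodide catalysis should cap the hindered hydroxyl as a hydrogenolysable acetal before it can relactonise.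

Step 13
Reactants: 19 methyl (2S)-5-(benzyloxy)-6-iodo-2-[(2R,3S)-3-methyl-5-oxooxolan-2-yl]-4-oxochromane-2-carboxylate (second portion); 22 benzyl (3S,4R)-4-[(benzyloxy)methoxy]-4-[(2S)-5-(benzyloxy)-6-iodo-2-(methoxycarbonyl)-4-oxochroman-2-yl]-3-methylbutanoate
Product: 24 methyl (2S)-5-(benzyloxy)-6-{(2S)-5-(benzyloxy)-2-[(1R,2S)-4-(benzyloxy)-1-[(benzyloxy)methoxy]-2-methyl-4-oxobutyl]-2-(methoxycarbonyl)-4-oxochroman-6-yl}-2-[(2R,3S)-3-methyl-5-oxooxolan-2-yl]-4-oxochromane-2-carboxylate, via pinacol boronate 23 (not isolated)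
Conditions: 19, B2pin2, PdCl2(dppf) (5 mol%), KOAc, dioxane, 85 °C; then 22, Pd(OAc)2 (5 mol%), SPhos, K3PO4, dioxane/H2O (20:1), 70 °C
Reagents that add atoms: none
Why: Miyaura borylation of the first iodide and Suzuki–Miyaura cross-coupling with the second in one pot should give the unsymmetrical biaryl, the biarylphosphine ligand coping with the two ortho-alkoxy partners.

Step 14
Reactants: 24 the fully protected biaryl
Product: 25 (3S,4R)-4-hydroxy-4-[(2S)-5-hydroxy-6-{(2S)-5-hydroxy-2-(methoxycarbonyl)-2-[(2R,3S)-3-methyl-5-oxooxolan-2-yl]-4-oxochroman-6-yl}-2-(methoxycarbonyl)-4-oxochroman-2-yl]-3-methylbutanoic acid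
Conditions: H2 (1 atm), Pd(OH)2/C, EtOAc, rt
Reagents that add atoms: none
Why: Global hydrogenolysis of the two benzyl ethers, the benzyl ester and the benzyloxymethyl acetal (which collapses to the alcohol and formaldehyde) under neutral conditions should free the γ-hydroxy acid without acid or base that would close it to the bis-lactone.

Compound list
1 | 2′,6′-dihydroxyacetophenone | CC(=O)c1c(O)cccc1O | starting material
2 | dimethyl oxalate | COC(=O)C(=O)OC | starting material
3 | methyl 4-(2,6-dihydroxyphenyl)-2,4-dioxobutanoate (formed as its sodium enolate) | COC(=O)C(=O)CC(=O)c1c(O)cccc1O | intermediate (not isolated)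
4 | methyl 5-hydroxy-4-oxo-4H-chromene-2-carboxylate | COC(=O)c1cc(=O)c2c(O)cccc2o1 | intermediate
5 | phenylacetylene | C#Cc1ccccc1 | starting material
6 | 2-(methoxycarbonyl)benzopyrylium triflate with a diisopropylsilylene bridge between O4 and O5 | COC(=O)c1cc2c3c(O[Si](C(C)C)(C(C)C)O2)cccc3[o+]1.[O-]S(=O)(=O)C(F)(F)F | intermediate (not isolated)
7 | (2S)-2-(phenylethynyl)-2H-chromene-2-carboxylate as the cyclic silyl enol ether (silicon bridging O4 and O5) | COC(=O)[C@]1(C#Cc2ccccc2)Oc2cccc3c2C(=C1)O[Si](C(C)C)(C(C)C)O3 | intermediate (not isolated)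
8 | methyl (2S)-5-hydroxy-4-oxo-2-(phenylethynyl)chromane-2-carboxylate | Oc1cccc2c1C(=O)C[C@@](C(=O)OC)(C#Cc1ccccc1)O2 | intermediate
9 | methyl (2S)-5-hydroxy-4-oxo-2-[(Z)-2-phenylethenyl]chromane-2-carboxylate | Oc1cccc2c1C(=O)C[C@@](C(=O)OC)(/C=C\c1ccccc1)O2 | intermediate
10 | secondary ozonide of 9 (3-phenyl-1,2,4-trioxolan-5-yl group on C2) | Oc1cccc2c1C(=O)C[C@@](C(=O)OC)(C1OOC(c3ccccc3)O1)O2 | intermediate (not isolated)
11 | methyl (2S)-2-formyl-5-hydroxy-4-oxochromane-2-carboxylate | Oc1cccc2c1C(=O)C[C@@](C(=O)OC)(C=O)O2 | intermediate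
12 | 2-bromoprop-2-en-1-ol | C=C(Br)CO | starting material
13 | methyl (2S)-5-hydroxy-2-[(1R)-1-hydroxy-2-(hydroxymethyl)prop-2-en-1-yl]-4-oxochromane-2-carboxylate | Oc1cccc2c1C(=O)C[C@@](C(=O)OC)([C@H](O)C(=C)CO)O2 | intermediate
14 | primary imidazole-1-carboxylate of diol 13 | Oc1cccc2c1C(=O)C[C@@](C(=O)OC)([C@H](O)C(=C)COC(=O)n1ccnc1)O2 | intermediate (not isolated)
15 | methyl (2S)-5-hydroxy-2-[(4R)-5-methylidene-2-oxo-1,3-dioxan-4-yl]-4-oxochromane-2-carboxylate | Oc1cccc2c1C(=O)C[C@@](C(=O)OC)([C@@H]1OC(=O)OCC1=C)O2 | intermediate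
16 | methyl (2S)-5-hydroxy-2-[(2R)-3-methylidene-5-oxooxolan-2-yl]-4-oxochromane-2-carboxylate | Oc1cccc2c1C(=O)C[C@@](C(=O)OC)([C@@H]1OC(=O)CC1=C)O2 | intermediate
17 | methyl (2S)-5-hydroxy-2-[(2R,3S)-3-methyl-5-oxooxolan-2-yl]-4-oxochromane-2-carboxylate | Oc1cccc2c1C(=O)C[C@@](C(=O)OC)([C@@H]1OC(=O)C[C@@H]1C)O2 | intermediate
18 | methyl (2S)-5-hydroxy-6-iodo-2-[(2R,3S)-3-methyl-5-oxooxolan-2-yl]-4-oxochromane-2-carboxylate | Oc1c(I)ccc2c1C(=O)C[C@@](C(=O)OC)([C@@H]1OC(=O)C[C@@H]1C)O2 | intermediate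
19 | methyl (2S)-5-(benzyloxy)-6-iodo-2-[(2R,3S)-3-methyl-5-oxooxolan-2-yl]-4-oxochromane-2-carboxylate | O(Cc3ccccc3)c1c(I)ccc2c1C(=O)C[C@@](C(=O)OC)([C@@H]4OC(=O)C[C@@H]4C)O2 | intermediate
20 | lithium (3S,4R)-4-[(2S)-5-(benzyloxy)-6-iodo-2-(methoxycarbonyl)-4-oxochroman-2-yl]-4-hydroxy-3-methylbutanoate | COC(=O)[C@@]1([C@H](O)[C@@H](C)CC(=O)[O-])CC(=O)c2c(ccc(I)c2OCc3ccccc3)O1.[Li+] | intermediate (not isolated)
21 | benzyl (3S,4R)-4-[(2S)-5-(benzyloxy)-6-iodo-2-(methoxycarbonyl)-4-oxochroman-2-yl]-4-hydroxy-3-methylbutanoate | COC(=O)[C@@]1([C@H](O)[C@@H](C)CC(=O)OCc3ccccc3)CC(=O)c2c(ccc(I)c2OCc4ccccc4)O1 | intermediate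
22 | benzyl (3S,4R)-4-[(benzyloxy)methoxy]-4-[(2S)-5-(benzyloxy)-6-iodo-2-(methoxycarbonyl)-4-oxochroman-2-yl]-3-methylbutanoate | COC(=O)[C@@]1([C@H](OCOCc5ccccc5)[C@@H](C)CC(=O)OCc3ccccc3)CC(=O)c2c(ccc(I)c2OCc4ccccc4)O1 | intermediate
23 | methyl (2S)-5-(benzyloxy)-2-[(2R,3S)-3-methyl-5-oxooxolan-2-yl]-4-oxo-6-(4,4,5,5-tetramethyl-1,3,2-dioxaborolan-2-yl)chromane-2-carboxylate | CC1(C)OB(OC1(C)C)c1ccc2c(c1OCc1ccccc1)C(=O)C[C@@](C(=O)OC)([C@@H]1OC(=O)C[C@@H]1C)O2 | intermediate (not isolated)
24 | C6–C6′ biaryl of the 5-benzyloxy lactone half and the benzyl ester/BOM ether seco half | COC(=O)[C@@]1([C@H](OCOCc5ccccc5)[C@@H](C)CC(=O)OCc3ccccc3)CC(=O)c2c(ccc(-c6ccc7c(c6OCc8ccccc8)C(=O)C[C@@](C(=O)OC)([C@@H]9OC(=O)C[C@@H]9C)O7)c2OCc4ccccc4)O1 | intermediate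
25 | (3S,4R)-4-hydroxy-4-[(2S)-5-hydroxy-6-{(2S)-5-hydroxy-2-(methoxycarbonyl)-2-[(2R,3S)-3-methyl-5-oxooxolan-2-yl]-4-oxochroman-6-yl}-2-(methoxycarbonyl)-4-oxochroman-2-yl]-3-methylbutanoic acid | COC(=O)[C@@]1([C@H](O)[C@@H](C)CC(=O)O)CC(=O)c2c(ccc(-c3ccc4c(c3O)C(=O)C[C@@](C(=O)OC)([C@@H]3OC(=O)C[C@@H]3C)O4)c2O)O1 | target

Total step count: 14. Longest linear sequence: 14 steps (1 to 14; compound 19 enters step 13 a second time as the boronate partner).

Steps most likely to fail

Step 7. The tethered alkoxide–π-allylpalladium intermediate may collapse by β-hydride loss (internal redox to an isopropenyl ketone) or by intermolecular O-allylation before it takes up CO. The fallback keeps the same bond-forming ring closure but uses an alkenyl- instead of an allyl-palladium species; it sets out from 11 and returns at 17. Bromoboration of propyne with BBr3 and quenching with pinacol gives (Z)-2-(2-bromoprop-1-en-1-yl)-4,4,5,5-tetramethyl-1,3,2-dioxaborolane F1. CrCl2/NiCl2 coupling of F1 with 11 gives the Z-borylated allylic alcohol methyl (2S)-5-hydroxy-2-[(1R,2Z)-1-hydroxy-2-methyl-3-(4,4,5,5-tetramethyl-1,3,2-dioxaborolan-2-yl)prop-2-en-1-yl]-4-oxochromane-2-carboxylate F2. NIS in MeCN replaces boron by iodine with retention to give methyl (2S)-5-hydroxy-2-[(1R,2Z)-1-hydroxy-3-iodo-2-methylprop-2-en-1-yl]-4-oxochromane-2-carboxylate F3. PdCl2(PPh3)2, CO (1 atm) and K2CO3 in THF close the butenolide methyl (2S)-5-hydroxy-2-[(2R)-3-methyl-5-oxo-2,5-dihydrofuran-2-yl]-4-oxochromane-2-carboxylate F4 by carbonylative lactonisation, again making C2′–C3′ in the ring-forming step. H2 over Rh/Al2O3 then reduces F4 from the face anti to the C2 substituent to give 17.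

Step 5. The alkenylchromium species may be lost by β-oxygen elimination or by protonolysis from its own hydroxyl, and facial selectivity at the aldehyde may be incomplete. The fallback sets out from 11 and returns at 13. CrCl2/NiCl2 coupling of 11 with 2-bromopropene, which has no β-oxygen, gives methyl (2S)-5-hydroxy-2-[(1R)-1-hydroxy-2-methylprop-2-en-1-yl]-4-oxochromane-2-carboxylate F5. Allylic hydroxylation of its methyl group with SeO2 (cat.) and t-BuOOH in CH2Cl2 then gives 13.

Step 11. Hydroxide may epimerise C2 through retro-oxa-Michael ring opening and reclosure, the methyl ester may be cleaved as well, and the hydroxy ester may relactonise before it is capped. The fallback sets out from 19 and returns at 25, with no protected seco monomer. One-pot borylation and Suzuki homocoupling of 19 (B2pin2, Pd(OAc)2, SPhos, K3PO4) gives the C2-symmetric dimethyl (2S,2′S)-5,5′-bis(benzyloxy)-2,2′-bis[(2R,3S)-3-methyl-5-oxooxolan-2-yl]-4,4′-dioxo-6,6′-bichromane-2,2′-dicarboxylate F6. Hydrogenolysis (H2, Pd(OH)2/C) gives the bis-lactone bisphenol dimethyl (2S,2′S)-5,5′-dihydroxy-2,2′-bis[(2R,3S)-3-methyl-5-oxooxolan-2-yl]-4,4′-dioxo-6,6′-bichromane-2,2′-dicarboxylate F7. LiOH (3 equiv, THF/H2O, 0 °C) first forms the two phenoxides, which deactivate both chromanones towards enolisation, and then opens one lactone statistically. Acidification to pH 5 gives 25; unreacted F7 and relactonised diacid are recycled.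

Further compounds
F1 | step 7 | (Z)-2-(2-bromoprop-1-en-1-yl)-4,4,5,5-tetramethyl-1,3,2-dioxaborolane | C/C(Br)=C/B1OC(C)(C)C(C)(C)O1
F2 | step 7 | methyl (2S)-5-hydroxy-2-[(1R,2Z)-1-hydroxy-2-methyl-3-(4,4,5,5-tetramethyl-1,3,2-dioxaborolan-2-yl)prop-2-en-1-yl]-4-oxochromane-2-carboxylate | Oc1cccc2c1C(=O)C[C@@](C(=O)OC)([C@H](O)/C(C)=C\B1OC(C)(C)C(C)(C)O1)O2
F3 | step 7 | methyl (2S)-5-hydroxy-2-[(1R,2Z)-1-hydroxy-3-iodo-2-methylprop-2-en-1-yl]-4-oxochromane-2-carboxylate | Oc1cccc2c1C(=O)C[C@@](C(=O)OC)([C@H](O)/C(C)=C\I)O2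
F4 | step 7 | methyl (2S)-5-hydroxy-2-[(2R)-3-methyl-5-oxo-2,5-dihydrofuran-2-yl]-4-oxochromane-2-carboxylate | Oc1cccc2c1C(=O)C[C@@](C(=O)OC)([C@@H]1OC(=O)C=C1C)O2
F5 | step 5 | methyl (2S)-5-hydroxy-2-[(1R)-1-hydroxy-2-methylprop-2-en-1-yl]-4-oxochromane-2-carboxylate | Oc1cccc2c1C(=O)C[C@@](C(=O)OC)([C@H](O)C(C)=C)O2
F6 | step 11 | dimethyl (2S,2′S)-5,5′-bis(benzyloxy)-2,2′-bis[(2R,3S)-3-methyl-5-oxooxolan-2-yl]-4,4′-dioxo-6,6′-bichromane-2,2′-dicarboxylate | c1(-c5ccc6c(c5OCc7ccccc7)C(=O)C[C@@](C(=O)OC)([C@@H]8OC(=O)C[C@@H]8C)O6)ccc2c(c1OCc3ccccc3)C(=O)C[C@@](C(=O)OC)([C@@H]4OC(=O)C[C@@H]4C)O2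
F7 | step 11 | dimethyl (2S,2′S)-5,5′-dihydroxy-2,2′-bis[(2R,3S)-3-methyl-5-oxooxolan-2-yl]-4,4′-dioxo-6,6′-bichromane-2,2′-dicarboxylate | c1(-c5ccc6c(c5O)C(=O)C[C@@](C(=O)OC)([C@@H]8OC(=O)C[C@@H]8C)O6)ccc2c(c1O)C(=O)C[C@@](C(=O)OC)([C@@H]4OC(=O)C[C@@H]4C)O2
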